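## Structural features

The target is a 3,3a-dihydro-1-benzofuran-6(2H)-one. Ring A is a six-membered cross-conjugated dienone (C4=C5 bearing OMe, C6=O, C7=C7a). Ring B is a tetrahydrofuran (O1, C2, C3, C3a, C7a) fused to ring A across the C3a–C7a bond. C3a is an sp3 all-carbon quaternary centre carrying the allyl group, C3 carries a methyl group and C2 the 3,4,5-trimethoxyphenyl group. These three centres are contiguous, configured (2S,3S,3aS), and each substituent is trans to its neighbour on ring B. O1 is both the ether oxygen of ring B and the donor of a vinylogous ester (O1–C7a=C7–C6=O), while C4=C5–C6=O is an α-methoxy enone. The fragile parts are the 4,4-disubstituted dienone (acid or heat can aromatise it with migration of the allyl group), the electron-rich benzylic C2–O1 bond (it can ionise) and the terminal alkene (it excludes hydrogenation and electrophilic oxidants). The real difficulty is the quaternary stereocentre C3a next to C3, in one absolute configuration, on a ring A that is not aromatic. The chosen plan exploits the fact that O1, C7a, C3a, C3 and C2 are the atom sequence of a γ-lactone: with C7a as carbonyl, C3a and C3 are the α- and β-carbons of a butenolide and C2 its γ-carbon, so methyl and allyl can be installed by conjugate addition and enolate alkylation under the control of the C2 aryl group.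

## Logic of the disconnections

**16 to 13.** The C4=C5 double bond and the O1–C7a enol ether bond are cut (retro-aldol condensation and retro-cyclodehydration). The dienone cannot be carried through organometallic steps, so ring A is opened to 13, where C4 is a masked aldehyde, C5 the methylene of a methoxymethyl ketone and C7a a ketone. Ring A disappears and no stereocentre is touched. The forward step must close two bonds and lose water twice under acid mild enough for 16; it can, because none of the three stereocentres is enolisable.

**13 to 10 and 11.** The C7–C7a bond is cut (retro-Claisen). C7a is at the acid oxidation level and coincides with the lactone carbonyl of 10; C5, C6 and C7 with the methoxy group are the three carbons of 11. The forward step needs enolisation of 11 at the methyl group (12) and addition to a carbonyl flanked by a quaternary carbon. The absence of α-hydrogen in 10 means it can act only as the electrophile.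

**10 to 7 and 8 (key step).** The C3–CH3 and C3a–CH2(allyl) bonds are cut. Both carbons lie β and α to the lactone carbonyl, so both bonds come from one conjugate addition–alkylation on 7. Two stereocentres, one of them quaternary, are removed and only the C2 centre remains on a flat ring. The forward step needs methyl anti to aryl and allyl anti to methyl, and an enolate (9) that survives until it is alkylated. The diethyl acetal is kept as the mask of C4: it is inert to cuprate and enolate, carries no acidic hydrogen, comes directly from commercial 2 and is released by the acid that closes ring A.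

**7 to 6.** The C3a–C7a bond and the acyl–O1 bond are cut (retro-carbonylative lactonisation). The carbonyl carbon comes from CO. The forward step needs the Z geometry of 6 and a base that does not remove the acidic C2–H of 7.

**6 to 4.** The carbon–iodine bond and the C3–H bond are removed across the alkyne. The hydroxyl group of 4 directs a trans-hydroalumination through 5, so regiochemistry and geometry are set by the substrate.

**4 to 1 and 2.** The C2–C3 bond (carbinol to alkyne) is cut. Both pieces are commercial. The forward step must set the only reagent-controlled stereocentre of the route, with R configuration.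

## Other disconnections considered

Alternative 1: The cut is the C3–C3a bond, formed by ring contraction while ring A stays aromatic.
- **Forward step:** irradiation of the 3-diazochroman-4-one A2 in methanol would expel N2, shift the aryl carbon C3a from the carbonyl carbon to C3 and trap the ketene as the ester A1. The C2/C3 trans relation would follow from the epimerisable ester.
- **In favour:** A2 would be reached from 1 by robust carbonyl and arene chemistry, and the photochemical Wolff rearrangement of cyclic α-diazo ketones is dependable. On the certainty of the key step this plan is the better one, and on C2/C3 control it is the equal of the chosen plan.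
- **Against:** A1 has no C3 methyl group, no allyl group and no dienone. Reduction of the ester to methyl, desilylation and a dearomatising C-allylation at C3a must follow. That last step must beat O-allylation and allylation at C7 and choose the face anti to the C3 methyl group, so the hardest element is deferred to the end. The C2 centre of A2 lies β to the ketone and can be lost by reversible retro-oxa-Michael ring opening under the basic conditions of diazo transfer.
- **Comparison:** structurally the chosen plan settles C3 and C3a in its key step, whereas this one settles only C3. Some nine to ten steps are estimated against six.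

Alternative 2: The cuts are C3a–C7a and C6–C7, a retro-Diels–Alder opening of ring A with C3, C2 and O1 as the tether.
- **Forward step:** heating A4 would add its vinylketene silyl acetal across the tethered alkoxypropiolate and give A3 after collapse of the C6 silyl methyl ketal.
- **In favour:** two rings and two C–C bonds form at once, and ring A emerges with the C5 methoxy group, the C6 ketone and both double bonds in place. On ring construction and on the length of the end-game (ester cleavage and decarboxylation only) this plan is better than the chosen one; on the number of skeletal bonds formed in the key step it is equal.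
- **Against:** A4 combines a push–pull ynol ether on a hindered benzylic alcohol with an acid- and moisture-labile ketene acetal. Its diene terminus C3a is 1,1-disubstituted, so one group must sit inside the s-cis diene and slow the cycloaddition. The C3a configuration rests on allylic strain in a flexible tether rather than on a 1,2-contact on a rigid ring. The anti C2/C3 pair must be made separately beforehand.
- **Comparison:** mechanistically the cycloaddition is concerted and has no endo/exo issue with an alkyne, but its facial selectivity is less predictable than the anti/anti relay on a butenolide. The route to A4 is estimated to be clearly longer than the three steps to 7.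

Alternative 3: The cut is the O1–C7a bond.
- **Forward step:** catalytic KOC(CH3)3 would let the C2 alkoxide of the prochiral dienone A6 add to one of its two enone β-carbons (5-exo-trig), giving the cis-fused A5 and fixing C3a.
- **In favour:** the step is catalytic, needs no cryogenic organometallic reagent, and creates the quaternary stereocentre from a prochiral carbon. On operational simplicity it is better than the chosen plan, and on the principle of using C3 to control C3a it is equal.
- **Against:** the two enone arms differ only through the C3 centre in a freely rotating side chain, and because the addition is reversible the outcome would be a thermodynamic mixture whose bias is uncertain. A5 lacks the C5 methoxy group and the C7=C7a double bond, so enone α-oxygenation, methylation and dehydrogenation must follow, under conditions in which retro-oxa-Michael opening could scramble C3a. A6 still requires the anti aryl carbinol/methyl pair attached to a quaternary dienone carbon.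
- **Comparison:** structurally the key step gives less of the target than the chosen one and leaves ring A at the wrong oxidation level. The total step count is estimated to be higher.

Key step: step 4

Assumption 1: (S)-BINOL is taken to direct the alkynylzinc to the Si face of the aryl aldehyde, as in related additions to aromatic aldehydes; if the sense proved opposite, (R)-BINOL would be used and nothing else changes.

Assumption 2: 13 is written as the open-chain hydroxy diketone; its enol and ring-closed hemiketal tautomers behave as the same compound in step 6.

Remark on the structures: the fixed structures were rechecked atom by atom and need no correction. The descriptors are 7 (5S), 10 (3S,4S,5S) and 16 (2S,3S,3aS). Carbinol 4 must be R, because the alkynyl carbon outranks aryl in 4 whereas aryl outranks the alkene carbon in 6 and 7.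

Step 1
Reactants: 1 3,4,5-trimethoxybenzaldehyde; 2 3,3-diethoxyprop-1-yne
Product: 4 (1R)-4,4-diethoxy-1-(3,4,5-trimethoxyphenyl)but-2-yn-1-ol, via ethylzinc acetylide 3 (not isolated)
Conditions: (S)-BINOL (40 mol %), Et2Zn, Cy2NH (5 mol %), Et2O, rt; Ti(OiPr)4; then 1, rt; aq NH4Cl
Reagents that add atoms: none
Why: BINOL–titanium-catalysed asymmetric addition of an alkynylzinc to an aromatic aldehyde; Et2Zn deprotonates 2 to 3, the chiral titanium BINOLate activates 1 and exposes its Si face, which should give the R carbinol. The acetal and the aryl ethers are inert to these reagents.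

Step 2
Reactants: 4 (1R)-4,4-diethoxy-1-(3,4,5-trimethoxyphenyl)but-2-yn-1-ol
Product: 6 (1S,2Z)-4,4-diethoxy-3-iodo-1-(3,4,5-trimethoxyphenyl)but-2-en-1-ol, via cyclic vinylalanate 5 (not isolated)
Conditions: NaAlH2(OCH2CH2OMe)2, THF, 0 °C; EtOAc; I2, THF, −78 → 0 °C
Reagents that add atoms: iodine, [I][I]
Why: Hydroxyl-directed trans-hydroalumination of a propargylic alcohol; the alkoxyaluminium hydride delivers hydride to the proximal alkyne carbon and places aluminium on the distal one in the five-membered alanate 5, and iodinolysis of the C–Al bond with retention gives the Z iodoalkene. The carbinol centre is not touched; its descriptor changes from R to S only because the priorities change.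

Step 3
Reactants: 6 (1S,2Z)-4,4-diethoxy-3-iodo-1-(3,4,5-trimethoxyphenyl)but-2-en-1-ol
Product: 7 (5S)-3-(diethoxymethyl)-5-(3,4,5-trimethoxyphenyl)furan-2(5H)-one
Conditions: Pd(PPh3)4 (5 mol %), CO (1 atm), K2CO3, THF, 40 °C
Reagents that add atoms: carbon monoxide, [C-]#[O+]
Why: Palladium-catalysed carbonylative lactonisation of a (Z)-3-iodoallylic alcohol; oxidative addition of the carbon–iodine bond to zerovalent palladium, CO insertion and capture of the acylpalladium by the cis hydroxyl group close the butenolide. The insoluble carbonate is chosen over an amine base so that the acidic C5–H of 7 is not removed.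

Step 4
Reactants: 7 (5S)-3-(diethoxymethyl)-5-(3,4,5-trimethoxyphenyl)furan-2(5H)-one; 8 allyl bromide
Product: 10 (3S,4S,5S)-3-allyl-3-(diethoxymethyl)-4-methyl-5-(3,4,5-trimethoxyphenyl)dihydrofuran-2(3H)-one, via lithium lactone enolate 9 (not isolated)
Conditions: Me2CuLi (from MeLi, CuBr·SMe2), Et2O/THF, −78 → −40 °C; then 8, DMPU, −78 → −20 °C; aq NH4Cl/NH3
Reagents that add atoms: lithium dimethylcuprate, [Li+].C[Cu-]C
Why: Me2CuLi forms a π-complex with the enoate, adds oxidatively to give a trivalent copper β-cuprio enolate and eliminates reductively, forming the C3–CH3 bond (benzofuran numbering) and enolate 9. The two faces of the flat butenolide differ only by the C2 aryl group, so methyl should be transferred anti to it, which sets C3 under the control of C2. Allyl bromide then alkylates the enolate carbon C3a in an SN2 reaction on the face opposite the adjacent C3 methyl group, which sets the quaternary centre under the control of C3 and leaves the diethoxymethyl group cis to methyl. No ring is closed; two C–C bonds and two stereocentres are added to the existing lactone ring. The closest known reaction type is the tandem cuprate conjugate addition–enolate alkylation of 5-substituted butenolides, which gives 3,4-trans-4,5-trans lactones. The step needs 1,4- over 1,2-addition (soft cuprate), C- over O-allylation (lithium enolate with a soft bromide in THF/DMPU) and no deprotonation of the doubly activated C2–H (weakly basic cuprate, low temperature). It also needs enolate 9 to keep its ethoxy groups, which is why it is held at or below −40 °C until the electrophile is present. The α-acetal slightly raises the electrophilicity of the acceptor and carries C4 at the aldehyde oxidation level without an acidic hydrogen.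

Step 5
Reactants: 10 (3S,4S,5S)-3-allyl-3-(diethoxymethyl)-4-methyl-5-(3,4,5-trimethoxyphenyl)dihydrofuran-2(3H)-one; 11 methoxyacetone
Product: 13 (5S,6S,7S)-5-(diethoxymethyl)-7-hydroxy-1-methoxy-6-methyl-5-(prop-2-en-1-yl)-7-(3,4,5-trimethoxyphenyl)heptane-2,4-dione, via lithium 3-methoxyprop-1-en-2-olate 12 (not isolated)
Conditions: LiN(iPr)2 (3 equiv), 11 (3 equiv), THF, −78 °C; then 10, −78 → −20 °C; aq NH4Cl
Reagents that add atoms: none
Why: Crossed Claisen acylation of a ketone enolate by a lactone; kinetic deprotonation of 11 at −78 °C should occur at the methyl group, and 10 has no α-hydrogen, so it can act only as the electrophile. Excess enolate deprotonates the β-diketone released by ring opening, which drives the addition; no stereocentre is formed or endangered.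

Step 6
Reactants: 13 (5S,6S,7S)-5-(diethoxymethyl)-7-hydroxy-1-methoxy-6-methyl-5-(prop-2-en-1-yl)-7-(3,4,5-trimethoxyphenyl)heptane-2,4-dione
Product: 16 (2S,3S,3aS)-5-methoxy-3-methyl-3a-(prop-2-en-1-yl)-2-(3,4,5-trimethoxyphenyl)-3,3a-dihydro-1-benzofuran-6(2H)-one, via enol ether keto aldehyde 14 (not isolated), via ring A aldol 15 (not isolated)
Conditions: 1 M HCl, THF, rt → 45 °C
Reagents that add atoms: none
Why: Acid-mediated cascade of acetal hydrolysis, cyclodehydration of the hydroxy β-diketone to the vinylogous ester 14 (its geometric isomers interconvert under acid) and intramolecular aldol condensation (6-enolendo-exo-trig) through 15 to the cross-conjugated dienone. C3a bears no hydrogen and C2 and C3 are not enolisable, so the three stereocentres should persist.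

## Compound list

1 | 3,4,5-trimethoxybenzaldehyde | COc1cc(C=O)cc(OC)c1OC | starting material
2 | 3,3-diethoxyprop-1-yne | C#CC(OCC)OCC | starting material
3 | (3,3-diethoxyprop-1-yn-1-yl)(ethyl)zinc | CC[Zn]C#CC(OCC)OCC | intermediate
4 | (1R)-4,4-diethoxy-1-(3,4,5-trimethoxyphenyl)but-2-yn-1-ol | O[C@H](c1cc(OC)c(OC)c(OC)c1)C#CC(OCC)OCC | intermediate
5 | sodium (5S)-3-(diethoxymethyl)-2,2-bis(2-methoxyethoxy)-5-(3,4,5-trimethoxyphenyl)-2,5-dihydro-1,2-oxaaluminol-2-uide (five-membered vinylalanate) | [Na+].CCOC(OCC)C1=C[C@@H](c2cc(OC)c(OC)c(OC)c2)O[Al-]1(OCCOC)OCCOC | intermediate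
6 | (1S,2Z)-4,4-diethoxy-3-iodo-1-(3,4,5-trimethoxyphenyl)but-2-en-1-ol | O[C@H](c1cc(OC)c(OC)c(OC)c1)/C=C(\I)C(OCC)OCC | intermediate
7 | (5S)-3-(diethoxymethyl)-5-(3,4,5-trimethoxyphenyl)furan-2(5H)-one | O=C1O[C@H](c2cc(OC)c(OC)c(OC)c2)C=C1C(OCC)OCC | intermediate
8 | allyl bromide (3-bromoprop-1-ene) | C=CCBr | starting material
9 | lithium (4S,5S)-3-(diethoxymethyl)-4-methyl-5-(3,4,5-trimethoxyphenyl)-4,5-dihydrofuran-2-olate | [Li+].CCOC(OCC)C1=C([O-])O[C@H](c2cc(OC)c(OC)c(OC)c2)[C@H]1C | intermediate
10 | (3S,4S,5S)-3-allyl-3-(diethoxymethyl)-4-methyl-5-(3,4,5-trimethoxyphenyl)dihydrofuran-2(3H)-one | C=CC[C@]1(C(OCC)OCC)C(=O)O[C@H](c2cc(OC)c(OC)c(OC)c2)[C@H]1C | intermediate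
11 | methoxyacetone (1-methoxypropan-2-one) | COCC(C)=O | starting material
12 | lithium 3-methoxyprop-1-en-2-olate | [Li+].[O-]C(=C)COC | intermediate
13 | (5S,6S,7S)-5-(diethoxymethyl)-7-hydroxy-1-methoxy-6-methyl-5-(prop-2-en-1-yl)-7-(3,4,5-trimethoxyphenyl)heptane-2,4-dione | COCC(=O)CC(=O)[C@](CC=C)(C(OCC)OCC)[C@H](C)[C@H](O)c1cc(OC)c(OC)c(OC)c1 | intermediate
14 | (2E,3R,4S,5S)-2-(3-methoxy-2-oxopropylidene)-4-methyl-3-(prop-2-en-1-yl)-5-(3,4,5-trimethoxyphenyl)oxolane-3-carbaldehyde (the isomer with the acyl group syn to C3; it equilibrates with the Z isomer under acid) | C=CC[C@]1(C=O)/C(=C\C(=O)COC)O[C@H](c2cc(OC)c(OC)c(OC)c2)[C@H]1C | intermediate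
15 | (2S,3S,3aS)-4-hydroxy-5-methoxy-3-methyl-3a-(prop-2-en-1-yl)-2-(3,4,5-trimethoxyphenyl)-3,3a,4,5-tetrahydro-1-benzofuran-6(2H)-one (mixture of epimers at C4 and C5) | C=CC[C@]12C(O)C(OC)C(=O)C=C1O[C@H](c1cc(OC)c(OC)c(OC)c1)[C@H]2C | intermediate
16 | (2S,3S,3aS)-5-methoxy-3-methyl-3a-(prop-2-en-1-yl)-2-(3,4,5-trimethoxyphenyl)-3,3a-dihydro-1-benzofuran-6(2H)-one | C=CC[C@]12C=C(OC)C(=O)C=C1O[C@H](c1cc(OC)c(OC)c(OC)c1)[C@H]2C | target

## Step count and least certain steps

Total step count: 6. Longest linear sequence: 6 steps (1 → 4 → 6 → 7 → 10 → 13 → 16); 2, 8 and 11 are commercial and enter directly.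

**Step 4 (key step).** The most likely failures are β-elimination of ethoxide from enolate 9 before it is alkylated, slow allylation of the copper-associated enolate at a carbon that becomes quaternary, and electron transfer from the cuprate with cleavage of the benzylic C–O bond. Fallback, from 7 back to 10: the conjugate addition would be run with Me2CuLi and Me3SiCl so that the enolate is trapped at once as (4S,5S)-3-(diethoxymethyl)-4-methyl-2-(trimethylsilyloxy)-5-(3,4,5-trimethoxyphenyl)-4,5-dihydrofuran F1. F1 would then be allylated under neutral conditions by palladium catalysis (Pd2(dba)3, dppe, allyl methyl carbonate, THF, reflux), the π-allyl electrophile again approaching anti to the C3 methyl group, to give 10.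

**Step 5.** Addition to a carbonyl flanked by a quaternary carbon may be slow or reversible. On warming, proton exchange may equilibrate 12 to the methoxy-substituted enolate, leading to self-condensation of 11 or to attack through the wrong carbon. Fallback, from 10 back to 13: the small, non-equilibrating nucleophile LiC≡CCH2OMe (methyl propargyl ether, nBuLi, THF, −78 °C) would add to the lactone to give (5S,6S,7S)-5-(diethoxymethyl)-7-hydroxy-1-methoxy-6-methyl-5-(prop-2-en-1-yl)-7-(3,4,5-trimethoxyphenyl)hept-2-yn-4-one F2. Conjugate addition of Et2NH in EtOH would give (2E,5S,6S,7S)-2-(diethylamino)-5-(diethoxymethyl)-7-hydroxy-1-methoxy-6-methyl-5-(prop-2-en-1-yl)-7-(3,4,5-trimethoxyphenyl)hept-2-en-4-one F3. Aqueous acid would hydrolyse the enaminone to 13 in the flask, which would continue to 16 under the conditions of step 6.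

**Step 6.** Acid may induce migration of the allyl group with aromatisation of ring A, or ionisation of the benzylic C2–O1 bond with loss of configuration at C2. The closure may also stall because the enol ether geometry that cannot reach the aldehyde predominates. Fallback, from 13 back to 16, with no compound outside the list: the acid treatment would be stopped at 14 under buffered conditions (pyridinium tosylate, wet acetone, rt) and 14 isolated. Ring A would then be closed under base (K2CO3, MeOH, rt), where reversible methoxide addition at C7a interconverts the enol ether isomers and E1cB dehydration of 15 completes the condensation.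

**Step 3.** Base may remove the doubly activated C5–H of 7, with loss of enantiomeric purity or double-bond migration, and oxidative addition next to the bulky acetal may be slow. Fallback, from 6 back to 7: carboxylation by halogen–lithium exchange (MeLi, then tBuLi, THF, −78 °C; CO2) would give, on mild acidification with citric acid, (2Z,4S)-2-(diethoxymethyl)-4-hydroxy-4-(3,4,5-trimethoxyphenyl)but-2-enoic acid F4, which should lactonise spontaneously to 7.

**Step 2.** The vinylalanate may lose ethoxide to form an allene, or the regiocontrol of the hydroalumination may be incomplete. Fallback, from 4 back to 6: ruthenium-catalysed trans-hydrosilylation ([Cp*Ru(MeCN)3]PF6, Et3SiH, CH2Cl2, 0 °C) places silicon on the distal alkyne carbon and would give (1S,2Z)-4,4-diethoxy-3-(triethylsilyl)-1-(3,4,5-trimethoxyphenyl)but-2-en-1-ol F5. Iododesilylation with retention (N-iodosuccinimide, 2,6-lutidine, (CF3)2CHOH/MeCN, 0 °C) would give 6.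

## Further compounds

F1 | step 4 | (4S,5S)-3-(diethoxymethyl)-4-methyl-2-(trimethylsilyloxy)-5-(3,4,5-trimethoxyphenyl)-4,5-dihydrofuran | CCOC(OCC)C1=C(O[Si](C)(C)C)O[C@H](c2cc(OC)c(OC)c(OC)c2)[C@H]1C
F2 | step 5 | (5S,6S,7S)-5-(diethoxymethyl)-7-hydroxy-1-methoxy-6-methyl-5-(prop-2-en-1-yl)-7-(3,4,5-trimethoxyphenyl)hept-2-yn-4-one | COCC#CC(=O)[C@](CC=C)(C(OCC)OCC)[C@H](C)[C@H](O)c1cc(OC)c(OC)c(OC)c1
F3 | step 5 | (2E,5S,6S,7S)-2-(diethylamino)-5-(diethoxymethyl)-7-hydroxy-1-methoxy-6-methyl-5-(prop-2-en-1-yl)-7-(3,4,5-trimethoxyphenyl)hept-2-en-4-one | COC/C(N(CC)CC)=C\C(=O)[C@](CC=C)(C(OCC)OCC)[C@H](C)[C@H](O)c1cc(OC)c(OC)c(OC)c1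
F0 | step 6 | none | none
F4 | step 3 | (2Z,4S)-2-(diethoxymethyl)-4-hydroxy-4-(3,4,5-trimethoxyphenyl)but-2-enoic acid | O[C@H](c1cc(OC)c(OC)c(OC)c1)/C=C(\C(O)=O)C(OCC)OCC
F5 | step 2 | (1S,2Z)-4,4-diethoxy-3-(triethylsilyl)-1-(3,4,5-trimethoxyphenyl)but-2-en-1-ol | O[C@H](c1cc(OC)c(OC)c(OC)c1)/C=C(\[Si](CC)(CC)CC)C(OCC)OCC
A1 | alternative 1 | methyl (2S,3S)-5-methoxy-6-(triisopropylsilyloxy)-2-(3,4,5-trimethoxyphenyl)-2,3-dihydro-1-benzofuran-3-carboxylate (trans) | c12cc(OC)c(O[Si](C(C)C)(C(C)C)C(C)C)cc1O[C@H](c1cc(OC)c(OC)c(OC)c1)[C@H]2C(=O)OC
A2 | alternative 1 | (2R)-3-diazo-6-methoxy-7-(triisopropylsilyloxy)-2-(3,4,5-trimethoxyphenyl)chroman-4-one | COc1cc2C(=O)C(=[N+]=[N-])[C@@H](c3cc(OC)c(OC)c(OC)c3)Oc2cc1O[Si](C(C)C)(C(C)C)C(C)C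
A3 | alternative 2 | tert-butyl (2S,3S,3aS)-5-methoxy-3-methyl-6-oxo-3a-(prop-2-en-1-yl)-2-(3,4,5-trimethoxyphenyl)-2,3,3a,6-tetrahydro-1-benzofuran-7-carboxylate | C=CC[C@]12C=C(OC)C(=O)C(C(=O)OC(C)(C)C)=C1O[C@H](c1cc(OC)c(OC)c(OC)c1)[C@H]2C
A4 | alternative 2 | tert-butyl 3-{[(1S,2S,3E)-6-(tert-butyldimethylsilyloxy)-5,6-dimethoxy-2-methyl-3-(prop-2-en-1-yl)-1-(3,4,5-trimethoxyphenyl)hexa-3,5-dien-1-yl]oxy}prop-2-ynoate (ketene acetal geometry not specified) | CC(C)(C)OC(=O)C#CO[C@H](c1cc(OC)c(OC)c(OC)c1)[C@@H](C)/C(CC=C)=C/C(OC)=C(OC)O[Si](C)(C)C(C)(C)C
A5 | alternative 3 | (2S,3S,3aR,7aR)-3-methyl-3a-(prop-2-en-1-yl)-2-(3,4,5-trimethoxyphenyl)-3,3a,7,7a-tetrahydro-1-benzofuran-6(2H)-one (cis-fused) | C=CC[C@]12C=CC(=O)C[C@H]1O[C@H](c1cc(OC)c(OC)c(OC)c1)[C@H]2C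
A6 | alternative 3 | 4-[(1S,2S)-1-hydroxy-1-(3,4,5-trimethoxyphenyl)propan-2-yl]-4-(prop-2-en-1-yl)cyclohexa-2,5-dien-1-one | C=CCC1(C=CC(=O)C=C1)[C@H](C)[C@H](O)c1cc(OC)c(OC)c(OC)c1
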